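E is the charge whose balance I write for this flask. You dose J into a stirred mixture of two phases, with Z in the second, and you want to know what stands at the asked time.

| flask | J | Z | E | remark | time | volume of the second phase over the first |
|---|---|---|---|---|---|---|
| epsilon | 0.010 M (fed, over 2.0 h) | 1.2 equiv | 10 mM | run made earlier; the fed solution adds 0.50 times the starting volume |  |  |
| eta | 0.015 M (fed, over 2.0 h) | 1.2 equiv | 10 mM | run made earlier; the fed solution adds 0.50 times the starting volume |  |  |
| alpha | 0.020 M (fed, over 2.0 h) | 1.2 equiv | 15 mM | run made earlier; the fed solution adds 0.50 times the starting volume |  |  |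
| flask | 0.020 M (fed, over 2.0 h) | 1.20 equiv | 10.0 mM | the fed solution adds 0.50 times the starting volume | 6.0 d | 2.0 |

| run | time / d | Q / % | J / % |
|---|---|---|---|
| epsilon | 1.04 | 7.4 | 33.6 |
| epsilon | 2.08 | 3.4 | 20.5 |
| epsilon | 3.00 | 2.5 | 15.4 |
| epsilon | 4.00 | 1.5 | 12.0 |
| epsilon | 5.00 | 1.7 | 11.3 |
| epsilon | 6.00 | 1.6 | 8.8 |
| epsilon | 8.00 | 2.2 | 7.3 |
| eta | 0.625 | 10.0 | 48.9 |
| eta | 0.833 | 9.2 | 43.0 |
| eta | 1.25 | 8.9 | 37.1 |
| eta | 2.08 | 7.4 | 32.4 |
| eta | 3.00 | 7.6 | 29.4 |
| eta | 5.00 | 5.9 | 27.5 |
| eta | 8.00 | 5.5 | 26.8 |
| alpha | 1.25 | 10.7 | 28.5 |
| alpha | 3.00 | 7.4 | 21.1 |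
| alpha | 4.00 | 6.7 | 21.1 |
| alpha | 6.00 | 6.3 | 19.9 |
| alpha | 8.00 | 5.9 | 18.1 |

(scatter of a reading: 0.5 percentage points)

- charges are per starting volume, the dose included; the dosed solution carries all of it
- in the second phase: Z; everything else is in the first
- charges count per volume of the first phase; a concentration in a rate is the amount of a species over the volume of its own phase; every rate counts per litre of the first phase
- the earlier runs hold the two phases in the same ratio of volumes as the flask asked about
- the reaction counts as stopped when no species that holds the J changes by six tenths of a point or more over the second half of the time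

- which holds at 6.0 d: what has brought the reaction to rest, or that it has not come to rest (it is still moving / all of J has reacted / forward and back rates have come level)
- how much Q there is at 6.0 d, in percent of the J charged
- amount of Q if the flask were left three thousand times as long, in percent of the J charged

Add the Q and J columns first. At the last reading, J + Q is 32.3% in eta and 24.0% in alpha. In epsilon, where cE equals cJ, it is down to 9.50%. So I take each E to remove one holder of J, and I write the balance of E, the limiting reagent of that loss, since its charge is smaller than that of J. For the flask this gives 50.0%, the surviving share: one minus cE over the charge of J.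

Now the flask in slow motion, as I reckon it. The dose lasts 2.0 h, and the earliest reading of any run comes later, at 0.625 d, so the first instants are unread. Q over J in eta reads 0.204 there and 0.205 at the last reading, while J falls from 48.9% to 26.8%. In eta, J + Q stands 6.5 percentage points above its surviving share at 2.08 d and 3.7 points above it at 3.00 d. The flask has twice eta's excess of J over E, so I expect rest well before the asked time.

At rest, J + Q equals 50.0%, and the ratio splits it. Alpha has the flask's charges of J and Z, and its last reading gives a ratio of 0.326, so my Q is 12.3%.

The forecast says forward and back rates have come level, with Q at 11.5% (10.2% to 12.8%) and 11.5% (9.5% to 13%) for the very long flask, holding that “E removes one J-holder each, irreversibly and stoichiometrically”. My figure stands above its 11.5%.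

The flask gives 11.4% of Q at 6.0 d and 11.4% when left very long: forward and back rates have come level. Waiting buys nothing: at 60.0 d Q is 11.4%. E stands at 0.020% of its charge, L at 50.0%, and J + Q at 50.0%, against the surviving share of 50.0%.

    J + G ⇌ Q (K = 42.0 L mol⁻¹, k = 3.56 L mol⁻¹ h⁻¹)
    G ⇌ Z, rate k2*([G] - [Z]/K2) per volume of the first phase (partition coefficient = 0.787, kL = 0.830 h⁻¹)
    J + E → L (k = 10.5 L mol⁻¹ h⁻¹)

Take J up to 0.050 M, with the same equivalents and the same cE: the surviving share becomes 80.0%. That flask ends with J at 49.6% and Q at 30.4%, together 80.0%.

The runs are simulated with constants of no real substance; scatter was added.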